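The dihydropyran ring of the chroman (O1, C2, C3, C4, C4a, C8a) is carried as a seven-membered 2,2-dimethyl-1,4-benzoxazepine and contracted by excision of the ring nitrogen. In one operation the key step turns the secondary amine into an isodiazene that loses N2 and joins C3 to C4 at the final saturated oxidation level. It exploits the benzylic C4 (on aromatic C4a), which stabilises the radical, while O1–C2(CH3)2 is already in place. The precursor is a 6-ethynyl-7-prenyl-8-silyloxy-tetrahydro-1,4-benzoxazepine made from prenylated phloroglucinaldehyde. Sonogashira annulation then builds the benzofuran, and lithiation–borylation with Zweifel olefination sets the (R)-3-methylbut-3-en-2-yl group.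

Key step: step 8

Remark: the side-chain stereocenter of the target is read as R. (+)-Sparteine, ethyl N,N-diisopropylcarbamate and the anomeric amide of step 8 are taken as purchasable reagents. Abbreviations: TIPS = triisopropylsilyl, prenyl = 3-methylbut-2-en-1-yl, Bpin = 4,4,5,5-tetramethyl-1,3,2-dioxaborolan-2-yl. Chroman numbering: O1, C2, C3, C4, C4a, C5–C8, C8a. Benzofuran numbering: O1, C2, C3, C3a, C4–C7, C7a.

Step 1
Reactants: 1 2,4,6-trihydroxybenzaldehyde
Product: 2 2,4,6-trihydroxy-3-prenylbenzaldehyde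
Conditions: prenyl bromide (1.0 equiv), DBU (1.0 equiv), THF, 0 °C to rt
Reagents that add atoms: prenyl bromide CC(C)=CCBr
Why: C-alkylation of the ambident phloroglucinol-type phenoxide at a ring carbon between two hydroxyls (phenoxide C-prenylation); both free ring positions of 1 are equivalent, so only one mono-C-prenyl isomer can form.

Step 2
Reactants: 2 2,4,6-trihydroxy-3-prenylbenzaldehyde
Product: 3 2,6-dihydroxy-3-prenyl-4-(TIPS-oxy)benzaldehyde
Conditions: TIPSCl (1.05 equiv), imidazole, DMF, 0 °C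
Reagents that add atoms: triisopropylsilyl chloride CC(C)[Si](Cl)(C(C)C)C(C)C
Why: Regioselective phenol silylation, since the 4-OH para to the formyl group is the most acidic hydroxyl and the only one not hydrogen-bonded to the carbonyl, so one equivalent of silyl chloride should go there.

Step 3
Reactants: 3 2,6-dihydroxy-3-prenyl-4-(TIPS-oxy)benzaldehyde
Product: 4 ethyl 2-[2-formyl-3-hydroxy-4-prenyl-5-(TIPS-oxy)phenoxy]-2-methylpropanoate
Conditions: BrC(CH3)2CO2Et (2 equiv), K2CO3, MeCN, 60 °C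
Reagents that add atoms: ethyl 2-bromo-2-methylpropanoate CCOC(=O)C(C)(C)Br
Why: Williamson-type O-alkylation with a tertiary α-bromo ester (the fibrate ether synthesis), in which the bulky electrophile should take the hydroxyl flanked by H and not the one shielded by prenyl, and the quaternary α-carbon excludes a following aldol closure.

Step 4
Reactants: 4 ethyl 2-[2-formyl-3-hydroxy-4-prenyl-5-(TIPS-oxy)phenoxy]-2-methylpropanoate
Product: 6 6-hydroxy-2,2-dimethyl-7-prenyl-8-(TIPS-oxy)-4,5-dihydro-1,4-benzoxazepin-3(2H)-one, via amino ester 5 (not isolated)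
Conditions: NH3 (7 M in MeOH), 3 Å MS, rt; NaBH4, 0 °C; then PhMe, AcOH (cat.), 100 °C
Reagents that add atoms: ammonia N
Why: Reductive amination through the hydrogen-bond-stabilised salicylaldimine gives the primary benzylamine, which on heating should close the seven-membered lactam by intramolecular aminolysis of the ester, helped by the gem-dimethyl group (7-exo-trig lactamisation).

Step 5
Reactants: 6 6-hydroxy-2,2-dimethyl-7-prenyl-8-(TIPS-oxy)-4,5-dihydro-1,4-benzoxazepin-3(2H)-one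
Product: 7 2,2-dimethyl-3-oxo-7-prenyl-8-(TIPS-oxy)-2,3,4,5-tetrahydro-1,4-benzoxazepin-6-yl trifluoromethanesulfonate
Conditions: PhNTf2, Et3N, DMAP (cat.), CH2Cl2, rt
Reagents that add atoms: N-phenylbis(trifluoromethanesulfonimide) O=S(=O)(N(c1ccccc1)S(=O)(=O)C(F)(F)F)C(F)(F)F
Why: Phenol triflation with the mild triflimide, which sulfonylates the phenoxide and leaves the lactam N–H alone.

Step 6
Reactants: 7 2,2-dimethyl-3-oxo-7-prenyl-8-(TIPS-oxy)-2,3,4,5-tetrahydro-1,4-benzoxazepin-6-yl trifluoromethanesulfonate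
Product: 8 2,2-dimethyl-7-prenyl-8-(TIPS-oxy)-6-[(trimethylsilyl)ethynyl]-4,5-dihydro-1,4-benzoxazepin-3(2H)-one
Conditions: TMS-acetylene, Pd(PPh3)2Cl2 (5 mol%), CuI (10 mol%), Et3N, DMF, 80 °C (sealed tube)
Reagents that add atoms: ethynyltrimethylsilane C#C[Si](C)(C)C
Why: Sonogashira coupling of an aryl triflate whose carbon is meta to both oxygen donors and so not deactivated, while the lactam nitrogen is too weakly nucleophilic and too constrained to add to the new alkyne.

Step 7
Reactants: 8 2,2-dimethyl-7-prenyl-8-(TIPS-oxy)-6-[(trimethylsilyl)ethynyl]-4,5-dihydro-1,4-benzoxazepin-3(2H)-one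
Product: 10 6-ethynyl-2,2-dimethyl-7-prenyl-8-(TIPS-oxy)-2,3,4,5-tetrahydro-1,4-benzoxazepine, via silylalkyne amine 9 (not isolated)
Conditions: AlH3·NMe2Et, THF, 0 °C to rt; then K2CO3 (cat.), MeOH, rt
Reagents that add atoms: none
Why: Alane should reduce the secondary lactam to the amine at or below room temperature without hydroaluminating the silyl-capped alkyne or attacking the aryl silyl ether, and methanolysis then removes only the alkynyl trimethylsilyl group (amide reduction, then protiodesilylation).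

Step 8
Reactants: 10 6-ethynyl-2,2-dimethyl-7-prenyl-8-(TIPS-oxy)-2,3,4,5-tetrahydro-1,4-benzoxazepine
Product: 12 5-ethynyl-2,2-dimethyl-6-prenyl-7-(TIPS-oxy)chroman, via isodiazene 11 (not isolated)
Conditions: N-(benzyloxy)-N-(pivaloyloxy)-4-(trifluoromethyl)benzamide (1.5 equiv), THF, 45 °C
Reagents that add atoms: none
Why: The amine displaces pivalate at the amide nitrogen of the anomeric amide, the N-amino-N-benzyloxyamide so formed expels benzyl 4-(trifluoromethyl)benzoate (HERON-type shift) to give isodiazene 11, and 11 loses N2 to a singlet benzylic/primary-alkyl 1,6-diradical that recombines at once. The closest known reaction type is the nitrogen deletion of benzylic secondary amines with anomeric amides, which contracts cyclic amines by one atom through the classical isodiazene extrusion. The six-membered O1–C2–C3–C4–C4a–C8a ring closes by intramolecular radical–radical recombination between C3 and benzylic C4, so the seven-membered oxazepine becomes the chroman while the O1–C2 and C4–C4a bonds are never touched. No stereocenter is formed. The step needs C–C recombination to beat fragmentation of the diradical to an ortho-quinone methide and isobutene, hydrogen-transfer disproportionation and tetrazene formation; the ring tether, which holds the two carbons at bonding distance when N2 leaves, and the benzylic stabilisation, which lets extrusion run at 45 °C, should secure this. The aryl silyl ether, the prenyl group and the terminal alkyne should not react with the electrophilic aminating reagent, and removing the nitrogen here also prevents hydroamination of the neighbouring alkyne in the later Pd/Cu step.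

Step 9
Reactants: 13 phloroglucinol
Product: 14 3,5-bis(TIPS-oxy)phenol
Conditions: TIPSCl (2.0 equiv), imidazole, DMF, 0 °C to rt
Reagents that add atoms: triisopropylsilyl chloride CC(C)[Si](Cl)(C(C)C)C(C)C
Why: Statistical silylation of a C3-symmetric triol held at the bis-ether by stoichiometry, the bis-ether being separable from mono- and tris-ether by chromatography.

Step 10
Reactants: 14 3,5-bis(TIPS-oxy)phenol
Product: 16 2-bromo-6-iodo-3,5-bis(TIPS-oxy)phenol, via monobromide 15 (not isolated)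
Conditions: NBS (1.0 equiv), i-Pr2NH (cat.), CH2Cl2, −78 °C; then NIS (1.05 equiv), −78 to 0 °C
Reagents that add atoms: N-bromosuccinimide O=C1CCC(=O)N1Br; N-iodosuccinimide O=C1CCC(=O)N1I
Why: Two consecutive electrophilic halogenations ortho to the free hydroxyl (amine-assisted ortho-halogenation of phenols), the para carbon being shielded between two triisopropylsilyloxy groups, so bromine should enter one ortho carbon and iodine the other.

Step 11
Reactants: 16 2-bromo-6-iodo-3,5-bis(TIPS-oxy)phenol; 12 5-ethynyl-2,2-dimethyl-6-prenyl-7-(TIPS-oxy)chroman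
Product: 18 7-bromo-2-[2,2-dimethyl-6-prenyl-7-(TIPS-oxy)chroman-5-yl]-4,6-bis(TIPS-oxy)-1-benzofuran, via alkynylphenol 17 (not isolated)
Conditions: Pd(PPh3)2Cl2 (5 mol%), CuI (10 mol%), Et3N, DMF, 60 then 90 °C
Reagents that add atoms: none
Why: Sonogashira coupling at the C–I bond (the hindered, electron-rich C–Br bond should stay inert) followed by copper- and base-promoted 5-endo-dig cyclisation of the ortho-alkynylphenoxide (benzofuran annulation), in which only the free hydroxyl between the two halogens can close, so the bromide ends at C7.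

Step 12
Reactants: 18 7-bromo-2-[2,2-dimethyl-6-prenyl-7-(TIPS-oxy)chroman-5-yl]-4,6-bis(TIPS-oxy)-1-benzofuran
Product: 19 2-[2,2-dimethyl-6-prenyl-7-(TIPS-oxy)chroman-5-yl]-7-Bpin-4,6-bis(TIPS-oxy)-1-benzofuran
Conditions: t-BuLi (2.1 equiv), THF, −78 °C; i-PrOBpin, −78 °C to rt
Reagents that add atoms: 2-isopropoxy-4,4,5,5-tetramethyl-1,3,2-dioxaborolane CC(C)OB1OC(C)(C)C(C)(C)O1
Why: Bromine–lithium exchange and trapping of the aryllithium with the isopropoxyboronate, the low temperature and the bulk of TIPS suppressing the anionic O-to-C silyl shift.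

Step 13
Reactants: 19 2-[2,2-dimethyl-6-prenyl-7-(TIPS-oxy)chroman-5-yl]-7-Bpin-4,6-bis(TIPS-oxy)-1-benzofuran
Product: 21 2-[2,2-dimethyl-6-prenyl-7-(TIPS-oxy)chroman-5-yl]-7-[(1S)-1-Bpin-ethyl]-4,6-bis(TIPS-oxy)-1-benzofuran, via boronate complex 20 (not isolated)
Conditions: EtOC(O)N(i-Pr)2, s-BuLi, (+)-sparteine, Et2O, −78 °C; add 19, −78 °C; then 35 °C
Reagents that add atoms: ethyl N,N-diisopropylcarbamate CCOC(=O)N(C(C)C)C(C)C
Why: Lithiation–borylation (sparteine-mediated carbamate lithiation, then Matteson-type 1,2-metallate rearrangement), in which (+)-sparteine should give the (R)-lithiated carbamate, boron takes the place of lithium with retention and the aryl group migrates with inversion as the carbamate leaves, so the benzylic stereocenter is set as S by reagent control.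

Step 14
Reactants: 21 2-[2,2-dimethyl-6-prenyl-7-(TIPS-oxy)chroman-5-yl]-7-[(1S)-1-Bpin-ethyl]-4,6-bis(TIPS-oxy)-1-benzofuran
Product: 24 2-[2,2-dimethyl-6-prenyl-7-(TIPS-oxy)chroman-5-yl]-7-[(2R)-3-methylbut-3-en-2-yl]-4,6-bis(TIPS-oxy)-1-benzofuran, via isopropenyl boronate complex 22 (not isolated), via iodoalkyl boronic ester 23 (not isolated)
Conditions: 2-bromopropene, t-BuLi, THF, −78 °C; add 21; I2, MeOH, −78 °C; NaOMe, −78 °C to rt; Na2S2O3 quench
Reagents that add atoms: 2-bromopropene C=C(C)Br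
Why: Zweifel olefination, in which iodine triggers a stereoretentive 1,2-migration of the benzylic carbon from boron to the alkenyl carbon and methoxide induces anti-elimination of boron and iodide, so the S boronate should give the R side chain (the descriptor changes only through CIP priorities).

Step 15
Reactants: 24 2-[2,2-dimethyl-6-prenyl-7-(TIPS-oxy)chroman-5-yl]-7-[(2R)-3-methylbut-3-en-2-yl]-4,6-bis(TIPS-oxy)-1-benzofuran
Product: 25 2-(7-hydroxy-2,2-dimethyl-6-prenylchroman-5-yl)-7-[(2R)-3-methylbut-3-en-2-yl]-1-benzofuran-4,6-diol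
Conditions: TBAF (3.5 equiv), AcOH (3.5 equiv), THF, 0 °C, under argon
Reagents that add atoms: none
Why: Fluoride cleavage of the three aryl silyl ethers under acetate buffering, with no acid present that could cyclise a phenol onto the prenyl or isopropenyl group and a benzylic C–H too weakly acidic to epimerise.

Compound list
1 | 2,4,6-trihydroxybenzaldehyde | O=Cc1c(O)cc(O)cc1O | starting material
2 | 2,4,6-trihydroxy-3-prenylbenzaldehyde | O=Cc1c(O)cc(O)c(CC=C(C)C)c1O | intermediate
3 | 2,6-dihydroxy-3-prenyl-4-(TIPS-oxy)benzaldehyde | O=Cc1c(O)cc(O[Si](C(C)C)(C(C)C)C(C)C)c(CC=C(C)C)c1O | intermediate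
4 | ethyl 2-[2-formyl-3-hydroxy-4-prenyl-5-(TIPS-oxy)phenoxy]-2-methylpropanoate | CCOC(=O)C(C)(C)Oc1cc(O[Si](C(C)C)(C(C)C)C(C)C)c(CC=C(C)C)c(O)c1C=O | intermediate
5 | ethyl 2-[2-(aminomethyl)-3-hydroxy-4-prenyl-5-(TIPS-oxy)phenoxy]-2-methylpropanoate (amino ester, not isolated) | CCOC(=O)C(C)(C)Oc1cc(O[Si](C(C)C)(C(C)C)C(C)C)c(CC=C(C)C)c(O)c1CN | intermediate
6 | 6-hydroxy-2,2-dimethyl-7-prenyl-8-(TIPS-oxy)-4,5-dihydro-1,4-benzoxazepin-3(2H)-one | CC1(C)Oc2cc(O[Si](C(C)C)(C(C)C)C(C)C)c(CC=C(C)C)c(O)c2CNC1=O | intermediate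
7 | 2,2-dimethyl-3-oxo-7-prenyl-8-(TIPS-oxy)-2,3,4,5-tetrahydro-1,4-benzoxazepin-6-yl trifluoromethanesulfonate | CC1(C)Oc2cc(O[Si](C(C)C)(C(C)C)C(C)C)c(CC=C(C)C)c(OS(=O)(=O)C(F)(F)F)c2CNC1=O | intermediate
8 | 2,2-dimethyl-7-prenyl-8-(TIPS-oxy)-6-[(trimethylsilyl)ethynyl]-4,5-dihydro-1,4-benzoxazepin-3(2H)-one | CC1(C)Oc2cc(O[Si](C(C)C)(C(C)C)C(C)C)c(CC=C(C)C)c(C#C[Si](C)(C)C)c2CNC1=O | intermediate
9 | 2,2-dimethyl-7-prenyl-8-(TIPS-oxy)-6-[(trimethylsilyl)ethynyl]-2,3,4,5-tetrahydro-1,4-benzoxazepine (silylalkyne amine, not isolated) | CC1(C)Oc2cc(O[Si](C(C)C)(C(C)C)C(C)C)c(CC=C(C)C)c(C#C[Si](C)(C)C)c2CNC1 | intermediate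
10 | 6-ethynyl-2,2-dimethyl-7-prenyl-8-(TIPS-oxy)-2,3,4,5-tetrahydro-1,4-benzoxazepine | CC1(C)Oc2cc(O[Si](C(C)C)(C(C)C)C(C)C)c(CC=C(C)C)c(C#C)c2CNC1 | intermediate
11 | N4-isodiazene (1,1-diazene) of 10 (not isolated) | CC1(C)Oc2cc(O[Si](C(C)C)(C(C)C)C(C)C)c(CC=C(C)C)c(C#C)c2C[N+](=[N-])C1 | intermediate
12 | 5-ethynyl-2,2-dimethyl-6-prenyl-7-(TIPS-oxy)chroman | C#Cc1c(CC=C(C)C)c(O[Si](C(C)C)(C(C)C)C(C)C)cc2OC(C)(C)CCc12 | intermediate
13 | phloroglucinol (benzene-1,3,5-triol) | Oc1cc(O)cc(O)c1 | starting material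
14 | 3,5-bis(TIPS-oxy)phenol | Oc1cc(O[Si](C(C)C)(C(C)C)C(C)C)cc(O[Si](C(C)C)(C(C)C)C(C)C)c1 | intermediate
15 | 2-bromo-3,5-bis(TIPS-oxy)phenol (monobromide, not isolated) | Oc1cc(O[Si](C(C)C)(C(C)C)C(C)C)cc(O[Si](C(C)C)(C(C)C)C(C)C)c1Br | intermediate
16 | 2-bromo-6-iodo-3,5-bis(TIPS-oxy)phenol | Oc1c(I)c(O[Si](C(C)C)(C(C)C)C(C)C)cc(O[Si](C(C)C)(C(C)C)C(C)C)c1Br | intermediate
17 | 2-bromo-6-{[2,2-dimethyl-6-prenyl-7-(TIPS-oxy)chroman-5-yl]ethynyl}-3,5-bis(TIPS-oxy)phenol (alkynylphenol, not isolated) | Oc1c(Br)c(O[Si](C(C)C)(C(C)C)C(C)C)cc(O[Si](C(C)C)(C(C)C)C(C)C)c1C#Cc1c(CC=C(C)C)c(O[Si](C(C)C)(C(C)C)C(C)C)cc2OC(C)(C)CCc12 | intermediate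
18 | 7-bromo-2-[2,2-dimethyl-6-prenyl-7-(TIPS-oxy)chroman-5-yl]-4,6-bis(TIPS-oxy)-1-benzofuran | Brc1c(O[Si](C(C)C)(C(C)C)C(C)C)cc(O[Si](C(C)C)(C(C)C)C(C)C)c2cc(-c3c(CC=C(C)C)c(O[Si](C(C)C)(C(C)C)C(C)C)cc4c3CCC(C)(C)O4)oc12 | intermediate
19 | 2-[2,2-dimethyl-6-prenyl-7-(TIPS-oxy)chroman-5-yl]-7-Bpin-4,6-bis(TIPS-oxy)-1-benzofuran | CC1(C)OB(OC1(C)C)c1c(O[Si](C(C)C)(C(C)C)C(C)C)cc(O[Si](C(C)C)(C(C)C)C(C)C)c2cc(-c3c(CC=C(C)C)c(O[Si](C(C)C)(C(C)C)C(C)C)cc4c3CCC(C)(C)O4)oc12 | intermediate
20 | lithium boronate complex of 19 with the (R)-1-(N,N-diisopropylcarbamoyloxy)ethyl group on boron (not isolated) | [Li+].C[C@H](OC(=O)N(C(C)C)C(C)C)[B-]1(OC(C)(C)C(C)(C)O1)c1c(O[Si](C(C)C)(C(C)C)C(C)C)cc(O[Si](C(C)C)(C(C)C)C(C)C)c2cc(-c3c(CC=C(C)C)c(O[Si](C(C)C)(C(C)C)C(C)C)cc4c3CCC(C)(C)O4)oc12 | intermediate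
21 | 2-[2,2-dimethyl-6-prenyl-7-(TIPS-oxy)chroman-5-yl]-7-[(1S)-1-Bpin-ethyl]-4,6-bis(TIPS-oxy)-1-benzofuran | C[C@H](B1OC(C)(C)C(C)(C)O1)c1c(O[Si](C(C)C)(C(C)C)C(C)C)cc(O[Si](C(C)C)(C(C)C)C(C)C)c2cc(-c3c(CC=C(C)C)c(O[Si](C(C)C)(C(C)C)C(C)C)cc4c3CCC(C)(C)O4)oc12 | intermediate
22 | lithium isopropenyl boronate complex of 21 (not isolated) | [Li+].C=C(C)[B-]1(OC(C)(C)C(C)(C)O1)[C@@H](C)c1c(O[Si](C(C)C)(C(C)C)C(C)C)cc(O[Si](C(C)C)(C(C)C)C(C)C)c2cc(-c3c(CC=C(C)C)c(O[Si](C(C)C)(C(C)C)C(C)C)cc4c3CCC(C)(C)O4)oc12 | intermediate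
23 | β-iodoalkyl boronic ester formed by 1,2-migration, 7-[(2R)-3-Bpin-4-iodo-3-methylbutan-2-yl] analogue (not isolated, boron-bearing carbon unassigned) | ICC(C)(B1OC(C)(C)C(C)(C)O1)[C@@H](C)c1c(O[Si](C(C)C)(C(C)C)C(C)C)cc(O[Si](C(C)C)(C(C)C)C(C)C)c2cc(-c3c(CC=C(C)C)c(O[Si](C(C)C)(C(C)C)C(C)C)cc4c3CCC(C)(C)O4)oc12 | intermediate
24 | 2-[2,2-dimethyl-6-prenyl-7-(TIPS-oxy)chroman-5-yl]-7-[(2R)-3-methylbut-3-en-2-yl]-4,6-bis(TIPS-oxy)-1-benzofuran | C=C(C)[C@@H](C)c1c(O[Si](C(C)C)(C(C)C)C(C)C)cc(O[Si](C(C)C)(C(C)C)C(C)C)c2cc(-c3c(CC=C(C)C)c(O[Si](C(C)C)(C(C)C)C(C)C)cc4c3CCC(C)(C)O4)oc12 | intermediate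
25 | 2-(7-hydroxy-2,2-dimethyl-6-prenylchroman-5-yl)-7-[(2R)-3-methylbut-3-en-2-yl]-1-benzofuran-4,6-diol | C=C(C)[C@@H](C)c1c(O)cc(O)c2cc(-c3c(CC=C(C)C)c(O)cc4c3CCC(C)(C)O4)oc12 | target

Total step count: 15 (steps 1–8 for the chroman alkyne, steps 9–10 for the halophenol, steps 11–15 for union and endgame).
Longest linear sequence: 13 steps (steps 1–8, then 11–15).

Steps most likely to fail

Step 8. N–N bond formation at the β-branched ring nitrogen may be slower than decomposition of the aminating reagent, and at 45 °C the diradical may fragment to an ortho-quinone methide and isobutene instead of recombining. The fallback sets out from 10 and builds the isodiazene stepwise so that it can be released below room temperature. Nitrosation with tert-butyl nitrite should give the N-nitrosamine F1, reduction with LiAlH4 in ether at 0 °C the N-aminoamine F2, and oxidation of F2 with yellow HgO in ethanol at 0 °C should generate isodiazene 11 and, after loss of N2, return to the route at 12.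

Step 13. Formation of the boronate complex between the sparteine-bound lithiated carbamate and the 7-boronate, which sits between the furan oxygen and a TIPS-oxy group, may be slow or reversible, which would erode enantiopurity or lead to protodeboronation. The fallback sets out from 18 and replaces steps 12 and 13. Stille coupling with tributyl(vinyl)stannane (Pd(PPh3)4, toluene, 100 °C) should give the 7-vinylbenzofuran F3. Copper hydride-catalysed Markovnikov hydroboration of F3 with pinacolborane (CuCl, NaOt-Bu, DTBM-SEGPHOS, the ligand enantiomer being chosen to deliver the S boronate) returns to the route at 21.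

Step 3. Displacement on the tertiary bromide by the hydrogen-bonded, weakly nucleophilic phenoxide may be outrun by elimination of the bromide to the methacrylate, by alkylation at the wrong hydroxyl or by loss of the silyl ether. The fallback sets out from 3 and replaces steps 3 and 4 by forming the C–N bond first and the aryl ether bond intramolecularly. Reductive amination with ammonia and NaBH4 should give the benzylamine F4, and N-acylation with 2-bromo-2-methylpropanoyl bromide (aqueous NaHCO3, CH2Cl2, 0 °C) the bromoamide F5. K2CO3 in DMF should then close the seven-membered ring by intramolecular O-alkylation of the less hindered phenoxide by the tertiary α-bromoamide, returning to the route at 6.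

Further compounds
F1 | step 8 | 6-ethynyl-2,2-dimethyl-4-nitroso-7-prenyl-8-(TIPS-oxy)-2,3,4,5-tetrahydro-1,4-benzoxazepine | CC1(C)Oc2cc(O[Si](C(C)C)(C(C)C)C(C)C)c(CC=C(C)C)c(C#C)c2CN(N=O)C1
F2 | step 8 | 6-ethynyl-2,2-dimethyl-7-prenyl-8-(TIPS-oxy)-2,3-dihydro-1,4-benzoxazepin-4(5H)-amine | CC1(C)Oc2cc(O[Si](C(C)C)(C(C)C)C(C)C)c(CC=C(C)C)c(C#C)c2CN(N)C1
F3 | step 13 | 2-[2,2-dimethyl-6-prenyl-7-(TIPS-oxy)chroman-5-yl]-7-ethenyl-4,6-bis(TIPS-oxy)-1-benzofuran | C=Cc1c(O[Si](C(C)C)(C(C)C)C(C)C)cc(O[Si](C(C)C)(C(C)C)C(C)C)c2cc(-c3c(CC=C(C)C)c(O[Si](C(C)C)(C(C)C)C(C)C)cc4c3CCC(C)(C)O4)oc12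
F4 | step 3 | 2-(aminomethyl)-4-prenyl-5-(TIPS-oxy)benzene-1,3-diol | NCc1c(O)cc(O[Si](C(C)C)(C(C)C)C(C)C)c(CC=C(C)C)c1O
F5 | step 3 | 2-bromo-N-[2,6-dihydroxy-3-prenyl-4-(TIPS-oxy)benzyl]-2-methylpropanamide | CC(C)(Br)C(=O)NCc1c(O)cc(O[Si](C(C)C)(C(C)C)C(C)C)c(CC=C(C)C)c1O
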